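**Retrosynthetic overview**
- The butanolide is closed last: a C7–O lactonisation of a ten-membered Z-cycloalkene seco-acid, which in the same flask installs C6–Cl and the C5=C16 methylene (selenium relay).
- The seco-acid comes from Z-selective ring-closing metathesis (C6=C7) of an acyclic diene carried on ring A.
- The diene comes from a ring A aldehyde by acryloyl-anion addition (C8–C9) and a chelate-controlled propanoate aldol (C8–C17); the upper chain comes from an asymmetric alkylzinc addition (C2–C3), followed by C11 methylation/hydroxylation.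
- Ring A (C1 and C10) comes from an enantioselective Diels–Alder reaction of an E-enal with an aminosiloxydiene.
- Ring order: ring A (cyclohexenone), then the ten-membered carbocycle, then the γ-lactone.

Assumptions: briarane numbering (C1–C20) is used for atom labels. C5 is carried as a 1:1 epimer mixture from the alkylzinc addition until the last step, where it becomes sp2. The sense of induction of the TADDOL in step 2 is not assigned in advance. That of every other chiral catalyst or auxiliary is assigned by analogy; the antipode would be used if it proved opposite.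

Step 1
Reactants: 1 2,2-dimethoxyacetaldehyde; 2 2-(triphenyl-λ5-phosphanylidene)propanal
Product: 3 (2E)-4,4-dimethoxy-2-methylbut-2-enal
Conditions: CH2Cl2, 23 °C
Reagents that add atoms: none
Why: Wittig olefination with a stabilised formyl ylide is E-selective and gives the trisubstituted enal with CHO and CH(OMe)2 trans.

Step 2
Reactants: 3 (2E)-4,4-dimethoxy-2-methylbut-2-enal; 4 (1E)-3-(tert-butyldimethylsilyloxy)-N,N-dimethylbuta-1,3-dien-1-amine
Product: 6 (1S,6S)-6-(dimethoxymethyl)-1-methyl-4-oxocyclohex-2-ene-1-carbaldehyde, via Diels–Alder cycloadduct 5 (not isolated)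
Conditions: α,α,α',α'-tetra(1-naphthyl)-TADDOL (20 mol%, its enantiomer chosen to give (1S,6S)-6), toluene, −78 °C; then AcCl, CH2Cl2, −78 °C
Reagents that add atoms: none
Why: Hydrogen-bond-catalysed Diels–Alder reaction in which the amino terminus bonds to the α-carbon, suprafacial addition to the E-enal sets the formyl (C2) and dimethoxymethyl (C9) groups trans on C1/C10, the TADDOL–formyl hydrogen bond selects the enal face, and AcCl then acylates the allylic amine and triggers β-elimination to the enone.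

Step 3
Reactants: 6 (1S,6S)-6-(dimethoxymethyl)-1-methyl-4-oxocyclohex-2-ene-1-carbaldehyde; 7 3-methylpenta-1,4-diene
Product: 11 (4S,5S)-5-(dimethoxymethyl)-4-methyl-4-[(1R,4RS)-4-methyl-1-(triethylsilyloxy)hex-5-en-1-yl]cyclohex-2-en-1-one, via diethyl(3-methylpent-4-en-1-yl)borane 8 (not isolated), via bis(3-methylpent-4-en-1-yl)zinc 9 (not isolated), via secondary alcohol 10 (not isolated)
Conditions: 7 (3 equiv), HBEt2 (from BH3·SMe2 + BEt3), 0 °C; ZnEt2, 0 °C, then vacuum; 6, Ti(OiPr)4, (1S,2S)-C6H10(NHSO2CF3)2 (8 mol%), toluene, −20 °C; aq. work-up; crude 10, Et3SiOSO2CF3, 2,6-lutidine, CH2Cl2, −78 °C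
Reagents that add atoms: triethylsilyl trifluoromethanesulfonate, CC[Si](CC)(CC)OS(=O)(=O)C(F)(F)F
Why: Hydroboration/boron–zinc exchange gives the dialkylzinc, which adds only to the aldehyde in a titanium bis(sulfonamide)-catalysed asymmetric organozinc addition (reagent-controlled Re-face attack sets 2R), and the crude carbinol is silylated so that O2 cannot interfere later.

Step 4
Reactants: 11 (4S,5S)-5-(dimethoxymethyl)-4-methyl-4-[(1R,4RS)-4-methyl-1-(triethylsilyloxy)hex-5-en-1-yl]cyclohex-2-en-1-one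
Product: 12 (4S,5S,6S)-5-(dimethoxymethyl)-4,6-dimethyl-4-[(1R,4RS)-4-methyl-1-(triethylsilyloxy)hex-5-en-1-yl]cyclohex-2-en-1-one
Conditions: LiN(iPr)2, THF, −78 °C; MeI, −78 → −40 °C
Reagents that add atoms: iodomethane, CI
Why: Kinetic α'-enolate alkylation: C1 is quaternary so only C11 can be deprotonated, and MeI enters trans to the C10 side chain (this configuration is irrelevant because C11 is re-enolised in step 5).

Step 5
Reactants: 12 (4S,5S,6S)-5-(dimethoxymethyl)-4,6-dimethyl-4-[(1R,4RS)-4-methyl-1-(triethylsilyloxy)hex-5-en-1-yl]cyclohex-2-en-1-one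
Product: 13 (4S,5R,6S)-5-(dimethoxymethyl)-6-hydroxy-4,6-dimethyl-4-[(1R,4RS)-4-methyl-1-(triethylsilyloxy)hex-5-en-1-yl]cyclohex-2-en-1-one
Conditions: KN(SiMe3)2, THF, −78 °C; 3-phenyl-2-(phenylsulfonyl)oxaziridine, −78 °C; aq. work-up
Reagents that add atoms: 3-phenyl-2-(phenylsulfonyl)oxaziridine, O=S(=O)(N1OC1c1ccccc1)c1ccccc1
Why: Davis oxaziridine hydroxylation of the tetrasubstituted potassium enolate, with the oxidant approaching the face anti to the C10 side chain and the axial C1 methyl group, so the new hydroxyl is trans to C9 (11S).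

Step 6
Reactants: 13 (4S,5R,6S)-5-(dimethoxymethyl)-6-hydroxy-4,6-dimethyl-4-[(1R,4RS)-4-methyl-1-(triethylsilyloxy)hex-5-en-1-yl]cyclohex-2-en-1-one
Product: 14 (1R,2S,6S)-2-hydroxy-2,6-dimethyl-6-[(1R,4RS)-4-methyl-1-(triethylsilyloxy)hex-5-en-1-yl]-3-oxocyclohex-4-ene-1-carbaldehyde
Conditions: pyridinium p-toluenesulfonate (cat.), acetone/H2O 10:1, 40 °C
Reagents that add atoms: water, O
Why: Mild acid-catalysed acetal hydrolysis unmasks the C9 aldehyde while the hindered triethylsilyl ether survives and prevents lactol formation with O2.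

Step 7
Reactants: 14 (1R,2S,6S)-2-hydroxy-2,6-dimethyl-6-[(1R,4RS)-4-methyl-1-(triethylsilyloxy)hex-5-en-1-yl]-3-oxocyclohex-4-ene-1-carbaldehyde; 15 methoxyallene
Product: 18 (4S,5S,6S)-6-hydroxy-4-[(1R,4RS)-1-hydroxy-4-methylhex-5-en-1-yl]-5-[(1R)-1-hydroxy-2-oxobut-3-en-1-yl]-4,6-dimethylcyclohex-2-en-1-one, via 1-lithio-1-methoxyallene 16 (not isolated), via allenyl ether carbinol 17 (not isolated)
Conditions: 15, n-C4H9Li, THF, −40 °C; 14, −78 °C; then 5% aq. H2SO4, THF, 0 → 23 °C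
Reagents that add atoms: water, O
Why: Lithiated methoxyallene acts as an acryloyl anion equivalent; the first equivalent forms the C11 lithium alkoxide, which shields the C12 ketone and chelates the aldehyde, so the chelate and Felkin–Anh models both direct attack anti to quaternary C1 (9R), and aqueous acid then hydrolyses the allenyl enol ether to the vinyl ketone and removes the silyl ether.

Step 8
Reactants: 18 (4S,5S,6S)-6-hydroxy-4-[(1R,4RS)-1-hydroxy-4-methylhex-5-en-1-yl]-5-[(1R)-1-hydroxy-2-oxobut-3-en-1-yl]-4,6-dimethylcyclohex-2-en-1-one; 19 tert-butyl propanoate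
Product: 21 tert-butyl (2R,3R)-3-hydroxy-3-{(R)-hydroxy[(1S,2S,6S)-2-hydroxy-6-[(1R,4RS)-1-hydroxy-4-methylhex-5-en-1-yl]-2,6-dimethyl-3-oxocyclohex-4-en-1-yl]methyl}-2-methylpent-4-enoate, via lithium E-enolate 20 (not isolated)
Conditions: 19, LiN(iPr)2 (5 equiv), THF, −78 °C; 18, −78 °C, 1 h; AcOH, −78 °C
Reagents that add atoms: none
Why: Cram-chelate aldol addition in which the O9 lithium alkoxide chelates the C8 ketone so the E-enolate adds 1,2 from the face anti to C10 (8R), and in the Zimmerman–Traxler chair the chelating C9 arm is axial and the vinyl group equatorial, which places the C17 methyl anti to the C8 hydroxyl (17R); the tert-butyl ester resists lactonisation onto O9.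

Step 9
Reactants: 21 tert-butyl (2R,3R)-3-hydroxy-3-{(R)-hydroxy[(1S,2S,6S)-2-hydroxy-6-[(1R,4RS)-1-hydroxy-4-methylhex-5-en-1-yl]-2,6-dimethyl-3-oxocyclohex-4-en-1-yl]methyl}-2-methylpent-4-enoate
Product: 22 tert-butyl (2R,3R)-3-{(R)-acetoxy[(1S,2S,6S)-6-[(1R,4RS)-1-acetoxy-4-methylhex-5-en-1-yl]-2-hydroxy-2,6-dimethyl-3-oxocyclohex-4-en-1-yl]methyl}-3-hydroxy-2-methylpent-4-enoate
Conditions: Ac2O, Et3N, DMAP (cat.), CH2Cl2, 0 → 23 °C
Reagents that add atoms: acetic anhydride, CC(=O)OC(C)=O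
Why: DMAP-catalysed acylation takes the two secondary alcohols (O2, O9) and leaves the two hindered tertiary alcohols (O8, O11) free.

Step 10
Reactants: 22 tert-butyl (2R,3R)-3-{(R)-acetoxy[(1S,2S,6S)-6-[(1R,4RS)-1-acetoxy-4-methylhex-5-en-1-yl]-2-hydroxy-2,6-dimethyl-3-oxocyclohex-4-en-1-yl]methyl}-3-hydroxy-2-methylpent-4-enoate
Product: 23 tert-butyl (1S,2R,5RS,6Z,8R,9R,10S,11S,17R)-2,9-diacetoxy-8,11-dihydroxy-12-oxobriara-6,13-dien-18-oate
Conditions: RuCl2(H2IMes)(=CH-C6H4-2-OiPr) (second-generation Hoveyda–Grubbs catalyst, H2IMes = 1,3-dimesitylimidazolidin-2-ylidene, 10 mol%), toluene (1 mM), 80 °C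
Reagents that add atoms: none
Why: Ring-closing metathesis of the two terminal vinyl groups, helped by the trans-disposed chains on ring A; the ten-membered ring favours the Z olefin, and the enone and free tertiary alcohols are tolerated.

Step 11
Reactants: 23 tert-butyl (1S,2R,5RS,6Z,8R,9R,10S,11S,17R)-2,9-diacetoxy-8,11-dihydroxy-12-oxobriara-6,13-dien-18-oate
Product: 24 (1S,2R,5RS,6Z,8R,9R,10S,11S,17R)-2,9-diacetoxy-8,11-dihydroxy-12-oxobriara-6,13-dien-18-oic acid
Conditions: CF3CO2H/CH2Cl2 1:4, 0 °C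
Reagents that add atoms: none
Why: Acidolysis of the tert-butyl ester with loss of isobutene; the tertiary allylic C8 alcohol is deactivated towards ionisation by the flanking acetoxy and carboxyl groups, and the acetates survive.

Step 12
Reactants: 24 (1S,2R,5RS,6Z,8R,9R,10S,11S,17R)-2,9-diacetoxy-8,11-dihydroxy-12-oxobriara-6,13-dien-18-oic acid
Product: 27 (1S,2R,6S,7R,8R,9R,10S,11S,17R)-2,9-diacetoxy-6-chloro-8,11-dihydroxy-12-oxobriara-5(16),13-dien-18,7-olide, via phenylselanyl lactone 25 (not isolated), via 5-ene lactone 26 (not isolated)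
Conditions: PhSeCl (1.05 equiv), pyridine (1.2 equiv), CH2Cl2, −78 °C; then N-chlorosuccinimide (2.3 equiv), −20 → 23 °C
Reagents that add atoms: N-chlorosuccinimide, O=C1CCC(=O)N1Cl
Why: Proposed new method: a one-flask selenium relay in which PhSeCl first effects 5-exo anti-phenylselenolactonisation of the Z-olefin (C7–O bond; 1,3-allylic strain keeps the C8 hydroxyl in the olefin plane so the carboxyl adds anti to C9, giving 7R), N-chlorosuccinimide then oxidises the selenide to a tetravalent chloroselenurane that eliminates away from oxygen to the 5-ene and releases PhSeCl, and the released PhSeCl, now catalytic, activates the new trisubstituted olefin on the face anti to C8 so that chloride enters C6 anti to selenium (6S) before a second oxidation/elimination towards C16 gives the exocyclic methylene; the closest known reactions are phenylselenolactonisation–selenoxide elimination and the PhSeCl-catalysed allylic chlorination of trisubstituted olefins by N-chlorosuccinimide, which have not been merged or run on a medium ring, and both C5 epimers are expected to converge because C5 becomes sp2.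

**Compound list**

1 | 2,2-dimethoxyacetaldehyde | COC(OC)C=O | starting material
2 | 2-(triphenyl-λ5-phosphanylidene)propanal | CC(C=O)=P(c1ccccc1)(c1ccccc1)c1ccccc1 | starting material
3 | (2E)-4,4-dimethoxy-2-methylbut-2-enal | COC(OC)/C=C(\C)C=O | intermediate
4 | (1E)-3-(tert-butyldimethylsilyloxy)-N,N-dimethylbuta-1,3-dien-1-amine | CN(C)/C=C/C(=C)O[Si](C)(C)C(C)(C)C | starting material
5 | (1R,2S,6S)-4-(tert-butyldimethylsilyloxy)-6-(dimethoxymethyl)-2-(dimethylamino)-1-methylcyclohex-3-ene-1-carbaldehyde | O=C[C@@]1(C)[C@@H](N(C)C)C=C(O[Si](C)(C)C(C)(C)C)C[C@@H]1C(OC)OC | intermediate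
6 | (1S,6S)-6-(dimethoxymethyl)-1-methyl-4-oxocyclohex-2-ene-1-carbaldehyde | O=C[C@@]1(C)C=CC(=O)C[C@@H]1C(OC)OC | intermediate
7 | 3-methylpenta-1,4-diene | C=CC(C)C=C | starting material
8 | diethyl(3-methylpent-4-en-1-yl)borane (racemic) | CCB(CC)CCC(C)C=C | intermediate
9 | bis(3-methylpent-4-en-1-yl)zinc | C=CC(C)CC[Zn]CCC(C)C=C | intermediate
10 | (4S,5S)-5-(dimethoxymethyl)-4-[(1R,4RS)-1-hydroxy-4-methylhex-5-en-1-yl]-4-methylcyclohex-2-en-1-one | C=CC(C)CC[C@@H](O)[C@@]1(C)C=CC(=O)C[C@@H]1C(OC)OC | intermediate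
11 | (4S,5S)-5-(dimethoxymethyl)-4-methyl-4-[(1R,4RS)-4-methyl-1-(triethylsilyloxy)hex-5-en-1-yl]cyclohex-2-en-1-one | C=CC(C)CC[C@@H](O[Si](CC)(CC)CC)[C@@]1(C)C=CC(=O)C[C@@H]1C(OC)OC | intermediate
12 | (4S,5S,6S)-5-(dimethoxymethyl)-4,6-dimethyl-4-[(1R,4RS)-4-methyl-1-(triethylsilyloxy)hex-5-en-1-yl]cyclohex-2-en-1-one | C=CC(C)CC[C@@H](O[Si](CC)(CC)CC)[C@@]1(C)C=CC(=O)[C@@H](C)[C@@H]1C(OC)OC | intermediate
13 | (4S,5R,6S)-5-(dimethoxymethyl)-6-hydroxy-4,6-dimethyl-4-[(1R,4RS)-4-methyl-1-(triethylsilyloxy)hex-5-en-1-yl]cyclohex-2-en-1-one | C=CC(C)CC[C@@H](O[Si](CC)(CC)CC)[C@@]1(C)C=CC(=O)[C@@](C)(O)[C@@H]1C(OC)OC | intermediate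
14 | (1R,2S,6S)-2-hydroxy-2,6-dimethyl-6-[(1R,4RS)-4-methyl-1-(triethylsilyloxy)hex-5-en-1-yl]-3-oxocyclohex-4-ene-1-carbaldehyde | C=CC(C)CC[C@@H](O[Si](CC)(CC)CC)[C@@]1(C)C=CC(=O)[C@@](C)(O)[C@@H]1C=O | intermediate
15 | methoxyallene (1-methoxypropa-1,2-diene) | COC=C=C | starting material
16 | 1-lithio-1-methoxypropa-1,2-diene | [Li]C(OC)=C=C | intermediate
17 | (4S,5S,6S)-6-hydroxy-5-[(1R)-1-hydroxy-2-methoxybuta-2,3-dien-1-yl]-4,6-dimethyl-4-[(1R,4RS)-4-methyl-1-(triethylsilyloxy)hex-5-en-1-yl]cyclohex-2-en-1-one | C=CC(C)CC[C@@H](O[Si](CC)(CC)CC)[C@@]1(C)C=CC(=O)[C@@](C)(O)[C@@H]1[C@@H](O)C(OC)=C=C | intermediate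
18 | (4S,5S,6S)-6-hydroxy-4-[(1R,4RS)-1-hydroxy-4-methylhex-5-en-1-yl]-5-[(1R)-1-hydroxy-2-oxobut-3-en-1-yl]-4,6-dimethylcyclohex-2-en-1-one | C=CC(C)CC[C@@H](O)[C@@]1(C)C=CC(=O)[C@@](C)(O)[C@@H]1[C@@H](O)C(=O)C=C | intermediate
19 | tert-butyl propanoate | CCC(=O)OC(C)(C)C | starting material
20 | lithium E-enolate of tert-butyl propanoate (methyl trans to OLi) | C/C=C(/O[Li])OC(C)(C)C | intermediate
21 | tert-butyl (2R,3R)-3-hydroxy-3-{(R)-hydroxy[(1S,2S,6S)-2-hydroxy-6-[(1R,4RS)-1-hydroxy-4-methylhex-5-en-1-yl]-2,6-dimethyl-3-oxocyclohex-4-en-1-yl]methyl}-2-methylpent-4-enoate | C=CC(C)CC[C@@H](O)[C@@]1(C)C=CC(=O)[C@@](C)(O)[C@@H]1[C@@H](O)[C@@](O)(C=C)[C@@H](C)C(=O)OC(C)(C)C | intermediate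
22 | tert-butyl (2R,3R)-3-{(R)-acetoxy[(1S,2S,6S)-6-[(1R,4RS)-1-acetoxy-4-methylhex-5-en-1-yl]-2-hydroxy-2,6-dimethyl-3-oxocyclohex-4-en-1-yl]methyl}-3-hydroxy-2-methylpent-4-enoate | C=CC(C)CC[C@@H](OC(C)=O)[C@@]1(C)C=CC(=O)[C@@](C)(O)[C@@H]1[C@@H](OC(C)=O)[C@@](O)(C=C)[C@@H](C)C(=O)OC(C)(C)C | intermediate
23 | tert-butyl (1S,2R,5RS,6Z,8R,9R,10S,11S,17R)-2,9-diacetoxy-8,11-dihydroxy-12-oxobriara-6,13-dien-18-oate | C1C[C@@H](OC(C)=O)[C@@]2(C)C=CC(=O)[C@@](C)(O)[C@@H]2[C@@H](OC(C)=O)[C@](O)([C@@H](C)C(=O)OC(C)(C)C)/C=C\C1C | intermediate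
24 | (1S,2R,5RS,6Z,8R,9R,10S,11S,17R)-2,9-diacetoxy-8,11-dihydroxy-12-oxobriara-6,13-dien-18-oic acid | C1C[C@@H](OC(C)=O)[C@@]2(C)C=CC(=O)[C@@](C)(O)[C@@H]2[C@@H](OC(C)=O)[C@](O)([C@@H](C)C(=O)O)/C=C\C1C | intermediate
25 | (1S,2R,5RS,6R,7R,8R,9R,10S,11S,17R)-2,9-diacetoxy-8,11-dihydroxy-12-oxo-6-(phenylselanyl)briar-13-en-18,7-olide | CC1CC[C@@H](OC(C)=O)[C@@]2(C)C=CC(=O)[C@@](C)(O)[C@@H]2[C@@H](OC(C)=O)[C@]2(O)[C@@H](C)C(=O)O[C@H]2[C@@H]1[Se]c1ccccc1 | intermediate
26 | (1S,2R,5Z,7S,8S,9R,10S,11S,17R)-2,9-diacetoxy-8,11-dihydroxy-12-oxobriara-5,13-dien-18,7-olide (same spatial arrangement at C7 and C8 as in 27) | C/C1=C/[C@@H]2OC(=O)[C@H](C)[C@@]2(O)[C@H](OC(C)=O)[C@H]2[C@](C)(O)C(=O)C=C[C@]2(C)[C@H](OC(C)=O)CC1 | intermediate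
27 | CNP0261648.1, (1S,2R,6S,7R,8R,9R,10S,11S,17R)-2,9-diacetoxy-6-chloro-8,11-dihydroxy-12-oxobriara-5(16),13-dien-18,7-olide | C=C1CC[C@@H](OC(C)=O)[C@@]2(C)C=CC(=O)[C@@](C)(O)[C@@H]2[C@@H](OC(C)=O)[C@]2(O)[C@@H](C)C(=O)O[C@H]2[C@H]1Cl | target

**Step count and risks**

Total steps: 12. Longest linear sequence: 12 (steps 1–12).

The three steps most likely to fail:

Step 2 (Diels–Alder). The β-branched, α-methyl enal is outside the proven scope of the hydrogen-bond catalyst: it may react slowly, give low ee, or divert to the hetero-Diels–Alder adduct at the formyl group. The fallback sets out from 3 and comes back at 6, replacing catalyst control by auxiliary control. Enal 3 is warmed in toluene (23–60 °C) with the C2-symmetric diene (1E)-3-(tert-butyldimethylsilyloxy)-1-[(2S,5S)-2,5-diphenylpyrrolidin-1-yl]buta-1,3-diene F1. F1 is made in two operations from 4-methoxybut-3-en-2-one and (2S,5S)-2,5-diphenylpyrrolidine by amine exchange, then KN(SiMe3)2 and tert-butylchlorodimethylsilane. The thermal cycloaddition gives (1R,2S,6S)-4-(tert-butyldimethylsilyloxy)-6-(dimethoxymethyl)-2-[(2S,5S)-2,5-diphenylpyrrolidin-1-yl]-1-methylcyclohex-3-ene-1-carbaldehyde F2. Treatment of F2 with AcCl at −78 °C removes the auxiliary as its acetamide and gives 6.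

Step 10 (ring-closing metathesis). A ten-membered ring has to close onto a vinyl group that sits on a fully substituted carbinol carbon. The fallback sets out from 18 and comes back at 23, closing the ring before the tertiary carbinol exists. Triol 18 is cyclised with RuCl2(H2IMes)(=CH-C6H4-2-OiPr) in dilute toluene, using the less hindered vinyl ketone as the metathesis partner. This gives the macrocyclic enone (1S,2R,5RS,6Z,9R,10S,11S)-2,9,11-trihydroxy-17,18,19-trinorbriara-6,13-diene-8,12-dione F3. The chelate-controlled aldol of step 8 (enolate 20, THF, −78 °C) is then run on F3 and gives tert-butyl (1S,2R,5RS,6Z,8R,9R,10S,11S,17R)-2,8,9,11-tetrahydroxy-12-oxobriara-6,13-dien-18-oate F4. Acetylation of F4 as in step 9 gives 23.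

Step 12 (the proposed selenium relay). Possible failures are direct chlorolactonisation by N-chlorosuccinimide, elimination towards C4 instead of C16, or the wrong C6 epimer. The fallback sets out from 24 and comes back at 27 by known reactions run separately. Acid 24 undergoes iodolactonisation (I2, NaHCO3, MeCN, 0 °C) to (1S,2R,5RS,6R,7R,8R,9R,10S,11S,17R)-2,9-diacetoxy-8,11-dihydroxy-6-iodo-12-oxobriar-13-en-18,7-olide F5. Anti-dehydroiodination of F5 with DBU in toluene gives the 5-ene lactone 26, now isolated. The C5 epimer that cannot eliminate anti is routed instead through isolated 25 and H2O2/pyridine selenoxide syn-elimination. Lactone 26 is then chlorinated under the established PhSeCl-catalysed N-chlorosuccinimide conditions (10 mol% PhSeCl, CH2Cl2, 23 °C) to give 27.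

**Further compounds**

F1 | step 2 | (1E)-3-(tert-butyldimethylsilyloxy)-1-[(2S,5S)-2,5-diphenylpyrrolidin-1-yl]buta-1,3-diene | C=C(O[Si](C)(C)C(C)(C)C)/C=C/N1[C@H](c2ccccc2)CC[C@H]1c1ccccc1
F2 | step 2 | (1R,2S,6S)-4-(tert-butyldimethylsilyloxy)-6-(dimethoxymethyl)-2-[(2S,5S)-2,5-diphenylpyrrolidin-1-yl]-1-methylcyclohex-3-ene-1-carbaldehyde | O=C[C@@]1(C)[C@@H](N2[C@H](c3ccccc3)CC[C@H]2c2ccccc2)C=C(O[Si](C)(C)C(C)(C)C)C[C@@H]1C(OC)OC
F3 | step 10 | (1S,2R,5RS,6Z,9R,10S,11S)-2,9,11-trihydroxy-17,18,19-trinorbriara-6,13-diene-8,12-dione | C1C[C@@H](O)[C@@]2(C)C=CC(=O)[C@@](C)(O)[C@@H]2[C@@H](O)C(=O)/C=C\C1C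
F4 | step 10 | tert-butyl (1S,2R,5RS,6Z,8R,9R,10S,11S,17R)-2,8,9,11-tetrahydroxy-12-oxobriara-6,13-dien-18-oate | C1C[C@@H](O)[C@@]2(C)C=CC(=O)[C@@](C)(O)[C@@H]2[C@@H](O)[C@](O)([C@@H](C)C(=O)OC(C)(C)C)/C=C\C1C
F5 | step 12 | (1S,2R,5RS,6R,7R,8R,9R,10S,11S,17R)-2,9-diacetoxy-8,11-dihydroxy-6-iodo-12-oxobriar-13-en-18,7-olide | CC1CC[C@@H](OC(C)=O)[C@@]2(C)C=CC(=O)[C@@](C)(O)[C@@H]2[C@@H](OC(C)=O)[C@]2(O)[C@@H](C)C(=O)O[C@H]2[C@@H]1I
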